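**Retrosynthetic overview**

1. Ring letters: upper (robinetinidol) unit A/C/B, lower (epigallocatechin) unit D/F/E, galloyl G. Last skeletal bond is C4(ring C)–C8(ring D), made by an intramolecular Friedel–Crafts reaction through a temporary O3(upper)–Si–O7(lower) tether that delivers ring D cis to O3 (4β); upper-unit C2/C3 come from (+)-dihydrorobinetin (chiral pool).
2. Pyran ring F is never closed as a six-membered ring: it arises from the furan ring of a cis-2-aryl-3-(hydroxymethyl)-2,3-dihydrobenzofuran by a one-carbon ring expansion, in which the ring-D carbon (future C4a) shifts from C3 to the exocyclic CH2 (future C4) while tri-O-benzylgallate is captured at C3 with inversion. Ring F, the C3–O–galloyl bond and the (2R,3R)-cis array result in one operation.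
3. Enabling feature: C4a of ring D lies ortho to O1 and O5 and para to O7 (phloroglucinol pattern). This makes it an exceptional neighbouring and migrating group, and the bridged phenonium ion keeps C2 and inverts C3 exactly once.
4. The cis-dihydrobenzofuran comes from an enantioselective rhodium-carbenoid C–H insertion of an aryldiazoacetate into one of two identical ortho O–CH2–aryl ethers (that aryl becomes ring E); the diazo ester comes from a phloroglucinol triether by directed lithiation.
5. Ring order: furan ring (step 5) → pyran ring F by expansion (step 7) → temporary seven-membered O–Si–O ring (formed and removed in step 13); rings A, B, C, D, E and G arrive with the building blocks.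

Key step: step 7

Abbreviations: Ar = 3,4,5-tris(benzyloxy)phenyl; ArCH2 = 3,4,5-tris(benzyloxy)benzyl; TIPS = triisopropylsilyl; Bn = benzyl.

Remark: (+)-dihydrorobinetin and 3,4,5-tris(benzyloxy)benzyl alcohol are taken as purchasable; the 4-methoxy electrophile and its two silyl derivatives are carried as C4-epimer mixtures (drawn as the major 4R epimer), because C4 is ionised in the coupling step.

**Route**

Step 1
Reactants: 1 phloroglucinol (benzene-1,3,5-triol)
Product: 2 5-(triisopropylsilyloxy)benzene-1,3-diol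
Conditions: TIPSCl (1 equiv), imidazole, DMF, 0 °C to rt; 1 in threefold excess
Reagents that add atoms: triisopropylsilyl chloride, CC(C)[Si](Cl)(C(C)C)C(C)C
Why: Silyl ether formation; the excess of the symmetric triol should stop the reaction at the mono-ether, and the TIPS group marks the future O7 with a group that neither directs lithiation nor offers an insertable C–H bond and is orthogonal to benzyl ethers.

Step 2
Reactants: 2 5-(triisopropylsilyloxy)benzene-1,3-diol; 3 3,4,5-tris(benzyloxy)benzyl alcohol (ArCH2OH, 2.1 equiv)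
Product: 4 1,3-bis(ArCH2O)-5-(TIPSO)benzene
Conditions: PPh3, DIAD, THF, 0 °C to rt
Reagents that add atoms: none
Why: Mitsunobu etherification of both free phenols by the benzylic alcohol under neutral conditions, which avoids the C-benzylation that phloroglucinol phenoxides undergo under basic alkylation; the aryl silyl ether is stable.

Step 3
Reactants: 4 1,3-bis(ArCH2O)-5-(TIPSO)benzene
Product: 6 methyl 2-oxo-2-[2,6-bis(ArCH2O)-4-(TIPSO)phenyl]acetate, via aryllithium 5 (not isolated)
Conditions: n-BuLi (1.2 equiv), THF, 0 °C; then cannulation into (CO2Me)2 (3 equiv), THF, −78 °C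
Reagents that add atoms: dimethyl oxalate, COC(=O)C(=O)OC
Why: Directed ortho-lithiation followed by acylation: the only ring proton flanked by two coordinating alkoxy groups (between the two ArCH2O ethers) is removed, the bulky non-coordinating TIPSO group leaves its neighbours untouched, and inverse addition to excess dimethyl oxalate stops at the α-keto ester.

Step 4
Reactants: 6 methyl 2-oxo-2-[2,6-bis(ArCH2O)-4-(TIPSO)phenyl]acetate
Product: 8 methyl 2-diazo-2-[2,6-bis(ArCH2O)-4-(TIPSO)phenyl]acetate, via tosylhydrazone 7 (not isolated)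
Conditions: TsNHNH2, toluene, 60 °C; then DBU, CH2Cl2, rt
Reagents that add atoms: p-toluenesulfonyl hydrazide, Cc1ccc(cc1)S(=O)(=O)NN
Why: Condensation of the activated keto group with tosylhydrazide and base-induced loss of sulfinate from the hydrazone anion (Bamford–Stevens-type diazo synthesis) should give the aryldiazoacetate; ester and ethers are inert.

Step 5
Reactants: 8 methyl 2-diazo-2-[2,6-bis(ArCH2O)-4-(TIPSO)phenyl]acetate
Product: 9 methyl (2S,3R)-2-Ar-4-(ArCH2O)-6-(TIPSO)-2,3-dihydrobenzofuran-3-carboxylate (2,3-cis)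
Conditions: Rh2(PTTL)4 (dirhodium tetrakis[N-phthaloyl-tert-leucinate], 2 mol %; the enantiomer that delivers 2S,3R), toluene, −60 to −20 °C
Reagents that add atoms: none
Why: Intramolecular 1,5 C–H insertion of the donor/acceptor rhodium carbenoid into a benzylic C–H bond of an ortho O–CH2Ar ether (the two ortho ethers are identical, so either leads to the same constitution, and the para TIPS ether has no reachable C–H bond); the concerted insertion sets C2 and C3 together, cis as the kinetic outcome, with the absolute sense (2S,3R) imposed by the chiral carboxylate ligands (the catalyst enantiomer that gives this induction is chosen by trial).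

Step 6
Reactants: 9 methyl (2S,3R)-2-Ar-4-(ArCH2O)-6-(TIPSO)-2,3-dihydrobenzofuran-3-carboxylate
Product: 10 [(2S,3S)-2-Ar-4-(ArCH2O)-6-(TIPSO)-2,3-dihydrobenzofuran-3-yl]methanol (2,3-cis)
Conditions: i-Bu2AlH, CH2Cl2, −78 to 0 °C; aqueous potassium sodium tartrate work-up
Reagents that add atoms: none
Why: Ester reduction with i-Bu2AlH at low temperature without enolate formation, so that the kinetic cis configuration is kept (C3 becomes S by CIP priority only); silyl and benzyl ethers are inert.

Step 7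
Reactants: 10 [(2S,3S)-2-Ar-4-(ArCH2O)-6-(TIPSO)-2,3-dihydrobenzofuran-3-yl]methanol; 11 3,4,5-tris(benzyloxy)benzoic acid
Product: 14 (2R,3R)-2-Ar-5-(ArCH2O)-7-(TIPSO)chroman-3-yl 3,4,5-tris(benzyloxy)benzoate (2,3-cis; protected epigallocatechin gallate), via primary triflate 12 (not isolated), via bridged phenonium triflate 13 (not isolated)
Conditions: Tf2O (1.05 equiv), 2,6-di-tert-butyl-4-methylpyridine (1.5 equiv), CH2Cl2, −78 °C; then 11 (3 equiv) premixed with i-Pr2NEt (3 equiv), −78 to −20 °C
Reagents that add atoms: none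
Why: Proposed new method: triflation gives 12, whose benzofuran carbon C3a (the future C4a, ortho to O1 and O5 and para to O7) displaces triflate from the exocyclic CH2 from the rear to give the bridged phenonium ion 13, and the carboxylate of 11 then opens the three-membered ring at the secondary carbon (future C3) with cleavage of the C3–C3a bond, so that the furan ring becomes pyran ring F and the 3-O-galloyl ester is installed in the same operation. The closest known reaction types are the anchimerically assisted neophyl-type (Wagner–Meerwein) 1,2-aryl shifts of β-arylalkyl sulfonates through phenonium ions and the stereospecific one-carbon ring expansions of 2-(sulfonyloxyalkyl)oxolanes and of prolinol derivatives with carboxylate capture; the combination has not been shown on a dihydrobenzofuran-3-ylmethyl sulfonate with an external carboxylate. The transient cyclopropane closes by 3-exo-tet attack of the aryl ipso carbon, and ring F arises by expansion of the five-membered ring by one carbon, not by a cyclisation onto the arene. C2 is untouched and C3 is inverted once, because the carboxylate enters anti to the departing C3a; this converts the (2S,3S)-cis alcohol into the (2R,3R)-2,3-cis ester, the descriptor at C2 changing by CIP priority only. The step needs opening at the secondary carbon instead of return at CH2, and substitution instead of proton loss to a flav-3-ene or hydride shift from C2; the first should follow from the larger positive charge at the secondary carbon of an unsymmetrical phenonium ion and from relief of bicyclic strain, the second from the tightly bridging trioxygenated arene, the low temperature, the hindered non-nucleophilic base and the excess of a soluble ammonium carboxylate.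

Step 8
Reactants: 14 (2R,3R)-2-Ar-5-(ArCH2O)-7-(TIPSO)chroman-3-yl 3,4,5-tris(benzyloxy)benzoate
Product: 15 (2R,3R)-2-Ar-5-(ArCH2O)-7-hydroxychroman-3-yl 3,4,5-tris(benzyloxy)benzoate
Conditions: Bu4NF, AcOH, THF, 0 °C
Reagents that add atoms: none
Why: Fluoride-induced cleavage of the aryl silyl ether, buffered with acetic acid so that the phenoxide formed neither cleaves nor migrates the galloyl ester; benzyl-type ethers are inert.

Step 9
Reactants: 16 (+)-dihydrorobinetin, (2R,3R)-3,7-dihydroxy-2-(3,4,5-trihydroxyphenyl)chroman-4-one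
Product: 17 (2R,3R)-2-Ar-7-(benzyloxy)-3-hydroxychroman-4-one
Conditions: BnBr (4.4 equiv), K2CO3, DMF, rt, argon
Reagents that add atoms: benzyl bromide, BrCc1ccccc1
Why: Williamson etherification of the four phenols (K2CO3 does not deprotonate the secondary 3-OH); C2 and C3 come from the natural product and the 2,3-trans array is the thermodynamic one, so it should survive the mild base.

Step 10
Reactants: 17 (2R,3R)-2-Ar-7-(benzyloxy)-3-hydroxychroman-4-one
Product: 18 (2R,3S,4R)-2-Ar-7-(benzyloxy)chroman-3,4-diol (2,3-trans-3,4-trans)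
Conditions: NaBH4, THF–MeOH, 0 °C
Reagents that add atoms: none
Why: Hydride reduction of the chroman-4-one carbonyl should give mainly the 3,4-trans diol (4R), but the C4 configuration is of no consequence because C4 is ionised later.

Step 11
Reactants: 18 (2R,3S,4R)-2-Ar-7-(benzyloxy)chroman-3,4-diol
Product: 19 (2R,3S,4R)-2-Ar-7-(benzyloxy)-4-methoxychroman-3-ol (with its 4S epimer)
Conditions: camphorsulfonic acid (cat.), MeOH–CH2Cl2, rt
Reagents that add atoms: methanol, CO
Why: Acid-catalysed SN1 etherification: only the benzylic 4-OH ionises (cation stabilised by O1 and the 7-benzyloxy group of ring A) and is captured by methanol, which turns C4 into a latent leaving group and leaves the secondary 3-OH free; the C4 epimers converge in step 13.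

Step 12
Reactants: 19 (2R,3S,4R)-2-Ar-7-(benzyloxy)-4-methoxychroman-3-ol; 15 (2R,3R)-2-Ar-5-(ArCH2O)-7-hydroxychroman-3-yl 3,4,5-tris(benzyloxy)benzoate
Product: 21 diisopropylsilylene diether joining O3 of 19 to O7 of 15, via chlorosilane 20 (not isolated)
Conditions: i-Pr2SiCl2 (excess), imidazole, CH2Cl2, 0 °C, then removal of excess silane in vacuo; then 15, imidazole, DMAP (cat.), DMF, rt
Reagents that add atoms: dichlorodiisopropylsilane, CC(C)[Si](Cl)(Cl)C(C)C
Why: Temporary silicon connection by two successive silyl ether formations: the hindered secondary 3-OH is silylated with excess dichlorosilane to the monochlorosilane, whose remaining Si–Cl bond is displaced by the unhindered phenol 15; no stereocentre is touched.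

Step 13
Reactants: 21 diisopropylsilylene diether joining O3 of 19 to O7 of 15
Product: 23 protected dimer with free upper 3-OH and free lower 7-OH (upper C4, 4R, bonded to lower C8), via silylene-bridged dimer 22 (not isolated)
Conditions: Me3SiOTf (0.3 equiv), CH2Cl2 (dilute), −78 to −40 °C; pyridine quench; then HF·pyridine, THF, 0 °C
Reagents that add atoms: none
Why: Tether-directed intramolecular Friedel–Crafts alkylation (temporary silicon connection; the same principle as the known 3,4-cis-selective interflavan condensations of units joined through O3 by a diester tether): Me3SiOTf ionises the C4–OMe bond of either C4 epimer to the ring-A-stabilised benzylic cation, which the O3–Si–O7 tether lets ring D reach only on the face of O3 and only through a carbon ortho to O7, so that the new C4 stereocentre should form as 4R (3,4-cis, 4β) and bonding should occur at C8 rather than at C6, which is flanked by the bulky 5-O-benzylic ether; HF·pyridine then removes the silylene from the seven-membered ring.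

Step 14
Reactants: 23 protected dimer with free upper 3-OH and free lower 7-OH
Product: 24 robinetinidol-(4β→8)-epigallocatechin 3-O-gallate (target)
Conditions: H2 (1 atm), Pd(OH)2/C, THF–MeOH–H2O, rt
Reagents that add atoms: none
Why: Hydrogenolysis of the thirteen benzyl ethers and of the 5-O-(3,4,5-tribenzyloxybenzyl) ether over Pd(OH)2 under neutral conditions should release all phenols while the galloyl ester, the interflavan bond and the seven stereocentres stay untouched.

**Compound list**

1 | phloroglucinol (benzene-1,3,5-triol) | Oc1cc(O)cc(O)c1 | starting material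
2 | 5-(triisopropylsilyloxy)benzene-1,3-diol | CC(C)[Si](Oc1cc(O)cc(O)c1)(C(C)C)C(C)C | intermediate
3 | 3,4,5-tris(benzyloxy)benzyl alcohol (ArCH2OH) | OCc1cc(OCc2ccccc2)c(OCc2ccccc2)c(OCc2ccccc2)c1 | starting material
4 | 1,3-bis(ArCH2O)-5-(TIPSO)benzene | CC(C)[Si](Oc1cc(OCc2cc(OCc3ccccc3)c(OCc3ccccc3)c(OCc3ccccc3)c2)cc(OCc2cc(OCc3ccccc3)c(OCc3ccccc3)c(OCc3ccccc3)c2)c1)(C(C)C)C(C)C | intermediate
5 | 2,6-bis(ArCH2O)-4-(TIPSO)phenyllithium | [Li]c1c(OCc2cc(OCc3ccccc3)c(OCc3ccccc3)c(OCc3ccccc3)c2)cc(O[Si](C(C)C)(C(C)C)C(C)C)cc1OCc1cc(OCc2ccccc2)c(OCc2ccccc2)c(OCc2ccccc2)c1 | intermediate (not isolated)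
6 | methyl 2-oxo-2-[2,6-bis(ArCH2O)-4-(TIPSO)phenyl]acetate | COC(=O)C(=O)c1c(OCc2cc(OCc3ccccc3)c(OCc3ccccc3)c(OCc3ccccc3)c2)cc(O[Si](C(C)C)(C(C)C)C(C)C)cc1OCc1cc(OCc2ccccc2)c(OCc2ccccc2)c(OCc2ccccc2)c1 | intermediate
7 | N-tosylhydrazone of 6 | COC(=O)C(=NNS(=O)(=O)c1ccc(C)cc1)c1c(OCc2cc(OCc3ccccc3)c(OCc3ccccc3)c(OCc3ccccc3)c2)cc(O[Si](C(C)C)(C(C)C)C(C)C)cc1OCc1cc(OCc2ccccc2)c(OCc2ccccc2)c(OCc2ccccc2)c1 | intermediate (not isolated)
8 | methyl 2-diazo-2-[2,6-bis(ArCH2O)-4-(TIPSO)phenyl]acetate | COC(=O)C(=[N+]=[N-])c1c(OCc2cc(OCc3ccccc3)c(OCc3ccccc3)c(OCc3ccccc3)c2)cc(O[Si](C(C)C)(C(C)C)C(C)C)cc1OCc1cc(OCc2ccccc2)c(OCc2ccccc2)c(OCc2ccccc2)c1 | intermediate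
9 | methyl (2S,3R)-2-Ar-4-(ArCH2O)-6-(TIPSO)-2,3-dihydrobenzofuran-3-carboxylate (cis) | COC(=O)[C@H]1[C@@H](c2cc(OCc3ccccc3)c(OCc3ccccc3)c(OCc3ccccc3)c2)Oc2cc(O[Si](C(C)C)(C(C)C)C(C)C)cc(OCc3cc(OCc4ccccc4)c(OCc4ccccc4)c(OCc4ccccc4)c3)c12 | intermediate
10 | [(2S,3S)-2-Ar-4-(ArCH2O)-6-(TIPSO)-2,3-dihydrobenzofuran-3-yl]methanol (cis) | OC[C@H]1[C@@H](c2cc(OCc3ccccc3)c(OCc3ccccc3)c(OCc3ccccc3)c2)Oc2cc(O[Si](C(C)C)(C(C)C)C(C)C)cc(OCc3cc(OCc4ccccc4)c(OCc4ccccc4)c(OCc4ccccc4)c3)c12 | intermediate
11 | 3,4,5-tris(benzyloxy)benzoic acid | OC(=O)c1cc(OCc2ccccc2)c(OCc2ccccc2)c(OCc2ccccc2)c1 | starting material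
12 | trifluoromethanesulfonate of 10 | O=S(=O)(OC[C@H]1[C@@H](c2cc(OCc3ccccc3)c(OCc3ccccc3)c(OCc3ccccc3)c2)Oc2cc(O[Si](C(C)C)(C(C)C)C(C)C)cc(OCc3cc(OCc4ccccc4)c(OCc4ccccc4)c(OCc4ccccc4)c3)c12)C(F)(F)F | intermediate (not isolated)
13 | bridged phenonium triflate (former C3a bonded to both C3 and the former CH2; ion pair, one resonance form drawn) | C1[C@H]2[C@@H](c3cc(OCc4ccccc4)c(OCc4ccccc4)c(OCc4ccccc4)c3)[O+]=C3C=C(O[Si](C(C)C)(C(C)C)C(C)C)C=C(OCc4cc(OCc5ccccc5)c(OCc5ccccc5)c(OCc5ccccc5)c4)[C@]123.[O-]S(=O)(=O)C(F)(F)F | intermediate (not isolated)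
14 | (2R,3R)-2-Ar-5-(ArCH2O)-7-(TIPSO)chroman-3-yl 3,4,5-tris(benzyloxy)benzoate (cis) | O=C(O[C@@H]1Cc2c(OCc3cc(OCc4ccccc4)c(OCc4ccccc4)c(OCc4ccccc4)c3)cc(O[Si](C(C)C)(C(C)C)C(C)C)cc2O[C@@H]1c1cc(OCc2ccccc2)c(OCc2ccccc2)c(OCc2ccccc2)c1)c1cc(OCc2ccccc2)c(OCc2ccccc2)c(OCc2ccccc2)c1 | intermediate
15 | (2R,3R)-2-Ar-5-(ArCH2O)-7-hydroxychroman-3-yl 3,4,5-tris(benzyloxy)benzoate | O=C(O[C@@H]1Cc2c(OCc3cc(OCc4ccccc4)c(OCc4ccccc4)c(OCc4ccccc4)c3)cc(O)cc2O[C@@H]1c1cc(OCc2ccccc2)c(OCc2ccccc2)c(OCc2ccccc2)c1)c1cc(OCc2ccccc2)c(OCc2ccccc2)c(OCc2ccccc2)c1 | intermediate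
16 | (+)-dihydrorobinetin, (2R,3R)-3,7-dihydroxy-2-(3,4,5-trihydroxyphenyl)chroman-4-one | O=C1c2ccc(O)cc2O[C@H](c2cc(O)c(O)c(O)c2)[C@H]1O | starting material
17 | (2R,3R)-2-Ar-7-(benzyloxy)-3-hydroxychroman-4-one | O=C1c2ccc(OCc3ccccc3)cc2O[C@H](c2cc(OCc3ccccc3)c(OCc3ccccc3)c(OCc3ccccc3)c2)[C@H]1O | intermediate
18 | (2R,3S,4R)-2-Ar-7-(benzyloxy)chroman-3,4-diol | O[C@@H]1c2ccc(OCc3ccccc3)cc2O[C@H](c2cc(OCc3ccccc3)c(OCc3ccccc3)c(OCc3ccccc3)c2)[C@H]1O | intermediate
19 | (2R,3S,4R)-2-Ar-7-(benzyloxy)-4-methoxychroman-3-ol (major epimer drawn) | CO[C@@H]1c2ccc(OCc3ccccc3)cc2O[C@H](c2cc(OCc3ccccc3)c(OCc3ccccc3)c(OCc3ccccc3)c2)[C@H]1O | intermediate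
20 | 3-O-[chloro(diisopropyl)silyl] ether of 19 | CO[C@@H]1c2ccc(OCc3ccccc3)cc2O[C@H](c2cc(OCc3ccccc3)c(OCc3ccccc3)c(OCc3ccccc3)c2)[C@H]1O[Si](Cl)(C(C)C)C(C)C | intermediate (not isolated)
21 | diisopropylsilylene diether joining O3 of 19 to O7 of 15 | O=C(O[C@@H]1Cc2c(OCc3cc(OCc4ccccc4)c(OCc4ccccc4)c(OCc4ccccc4)c3)cc(O[Si](C(C)C)(C(C)C)O[C@H]3[C@H](OC)c4ccc(OCc5ccccc5)cc4O[C@@H]3c3cc(OCc4ccccc4)c(OCc4ccccc4)c(OCc4ccccc4)c3)cc2O[C@@H]1c1cc(OCc2ccccc2)c(OCc2ccccc2)c(OCc2ccccc2)c1)c1cc(OCc2ccccc2)c(OCc2ccccc2)c(OCc2ccccc2)c1 | intermediate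
22 | silylene-bridged dimer: upper C4 (R) bonded to lower C8, O3(upper)–Si(i-Pr)2–O7(lower) in a seven-membered ring | O=C(O[C@@H]1Cc2c(OCc7cc(OCc6ccccc6)c(OCc6ccccc6)c(OCc6ccccc6)c7)cc(O[Si]5(C(C)C)C(C)C)c([C@H]3c4ccc(OCc6ccccc6)cc4O[C@H](c7cc(OCc6ccccc6)c(OCc6ccccc6)c(OCc6ccccc6)c7)[C@H]3O5)c2O[C@@H]1c7cc(OCc6ccccc6)c(OCc6ccccc6)c(OCc6ccccc6)c7)c7cc(OCc6ccccc6)c(OCc6ccccc6)c(OCc6ccccc6)c7 | intermediate (not isolated)
23 | protected dimer, free upper 3-OH and lower 7-OH, thirteen O-benzyl groups and the 5-O-ArCH2 ether in place | O=C(O[C@@H]1Cc2c(OCc6cc(OCc5ccccc5)c(OCc5ccccc5)c(OCc5ccccc5)c6)cc(O)c([C@H]3c4ccc(OCc5ccccc5)cc4O[C@H](c6cc(OCc5ccccc5)c(OCc5ccccc5)c(OCc5ccccc5)c6)[C@H]3O)c2O[C@@H]1c6cc(OCc5ccccc5)c(OCc5ccccc5)c(OCc5ccccc5)c6)c6cc(OCc5ccccc5)c(OCc5ccccc5)c(OCc5ccccc5)c6 | intermediate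
24 | robinetinidol-(4β→8)-epigallocatechin 3-O-gallate | O=C(O[C@@H]1Cc2c(O)cc(O)c([C@H]3c4ccc(O)cc4O[C@H](c4cc(O)c(O)c(O)c4)[C@H]3O)c2O[C@@H]1c1cc(O)c(O)c(O)c1)c1cc(O)c(O)c(O)c1 | target

**Step count and risks**

Total step count: 14 (steps 1–8 lower unit, steps 9–11 upper unit, steps 12–14 union and deprotection).
Longest linear sequence: 11 steps (1–8, then 12–14).

Steps most likely to fail:

1. Step 7 (Proposed new method). The bridged ion may collapse by proton loss to a flav-3-ene or by hydride shift from C2, or be captured at the primary carbon without ring expansion; partial opening to a free C3 cation would erode the cis relationship. Fallback by known chemistry, setting out from 10 and coming back at 14: alcohol 10 is converted with MsCl and Et3N into the primary mesylate F1. Buffered solvolysis of F1 in aqueous hexafluoroisopropanol with 2,6-lutidine, the classical aryl-assisted solvolytic 1,2-shift with water as the capturing nucleophile, should give the ring-expanded (2R,3R)-chroman-3-ol F2. Should C3 form as an epimer mixture, Dess–Martin oxidation to the chroman-3-one F3 and reduction with LiBH(s-Bu)3 (hydride anti to the 2-aryl group, the known 2,3-cis-selective reduction of flavan-3-ones) funnel everything back to the cis alcohol F2. Steglich esterification of F2 with 11 (DCC, DMAP) then returns 14.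

2. Step 13. The tethered arene may bond through C6 instead of C8, or Me3SiOTf may strip the acid-labile 5-O-(trialkoxybenzyl) ether or scramble the silylene before the C–C bond forms. Fallback by known chemistry, setting out from 15 and 16 and coming back at 24: hydrogenolysis of 15 (H2, Pd(OH)2/C) gives free (−)-epigallocatechin gallate F4, and NaBH4 reduction of 16 gives the free (2R,3S,4R)-flavan-3,4-diol leucorobinetinidin F5. Condensation of F5 with an excess of F4 in dilute aqueous HCl at rt, the biomimetic flavan-3,4-diol/flavan-3-ol coupling that is known to give both 4α- and 4β-(4→8) dimers from 5-deoxy diols, followed by Sephadex LH-20 and reversed-phase chromatography, should deliver 24 directly. Separation then replaces tether control.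

3. Step 5. The two ortho substituents twist the carbenoid out of the arene plane, which may blunt the enantio- and cis-discrimination of the chiral dirhodium catalyst. Fallback, setting out from 8 and coming back at 9: decomposition of 8 with achiral Rh2(OAc)4 gives the racemic cis ester F6 (kinetic cis insertion), which is resolved on a chiral stationary phase (preparative supercritical-fluid chromatography) to give 9; asymmetric catalysis is thus replaced by racemic synthesis and resolution.

**Further compounds**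

F1 | step 7 | methanesulfonate of 10 | CS(=O)(=O)OC[C@H]1[C@@H](c2cc(OCc3ccccc3)c(OCc3ccccc3)c(OCc3ccccc3)c2)Oc2cc(O[Si](C(C)C)(C(C)C)C(C)C)cc(OCc3cc(OCc4ccccc4)c(OCc4ccccc4)c(OCc4ccccc4)c3)c12
F2 | step 7 | (2R,3R)-2-Ar-5-(ArCH2O)-7-(TIPSO)chroman-3-ol | O[C@@H]1Cc2c(OCc3cc(OCc4ccccc4)c(OCc4ccccc4)c(OCc4ccccc4)c3)cc(O[Si](C(C)C)(C(C)C)C(C)C)cc2O[C@@H]1c1cc(OCc2ccccc2)c(OCc2ccccc2)c(OCc2ccccc2)c1
F3 | step 7 | (2R)-2-Ar-5-(ArCH2O)-7-(TIPSO)chroman-3-one | O=C1Cc2c(OCc3cc(OCc4ccccc4)c(OCc4ccccc4)c(OCc4ccccc4)c3)cc(O[Si](C(C)C)(C(C)C)C(C)C)cc2O[C@@H]1c1cc(OCc2ccccc2)c(OCc2ccccc2)c(OCc2ccccc2)c1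
F4 | step 13 | (−)-epigallocatechin gallate | O=C(O[C@@H]1Cc2c(O)cc(O)cc2O[C@@H]1c1cc(O)c(O)c(O)c1)c1cc(O)c(O)c(O)c1
F5 | step 13 | leucorobinetinidin, (2R,3S,4R)-2-(3,4,5-trihydroxyphenyl)chroman-3,4,7-triol | O[C@@H]1c2ccc(O)cc2O[C@H](c2cc(O)c(O)c(O)c2)[C@H]1O
F6 | step 5 | racemic cis methyl 2-Ar-4-(ArCH2O)-6-(TIPSO)-2,3-dihydrobenzofuran-3-carboxylate (both enantiomers) | COC(=O)[C@H]1[C@@H](c2cc(OCc3ccccc3)c(OCc3ccccc3)c(OCc3ccccc3)c2)Oc2cc(O[Si](C(C)C)(C(C)C)C(C)C)cc(OCc3cc(OCc4ccccc4)c(OCc4ccccc4)c(OCc4ccccc4)c3)c12.COC(=O)[C@@H]1[C@H](c2cc(OCc3ccccc3)c(OCc3ccccc3)c(OCc3ccccc3)c2)Oc2cc(O[Si](C(C)C)(C(C)C)C(C)C)cc(OCc3cc(OCc4ccccc4)c(OCc4ccccc4)c(OCc4ccccc4)c3)c12
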